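**Retrosynthetic overview**
- The target is reached from a stilbene phenol carrying two benzyl ethers: one hydrogenation saturates the C=C bond and frees both phenols.
- Feature the plan rests on: ring A is a resorcinol monomethyl ether (C1 arylethyl, C2 benzyl, C3 OH, C5 OMe, H at C4 and C6). This is the pattern of a folded 1,3,5-tricarbonyl chain in which C5 is fixed as a methyl enol ether, C3 and C1 are ketones and C2 bears the benzyl group.
- Ring A is the only ring made. It comes from an acyclic 2-benzyl-1,3-diketone with a β-methoxy enone at one end and a cinnamoyl group at the other: the enol-ether methyl becomes C6 and bonds to the cinnamoyl carbonyl carbon C1 (vinylogous aldol), then water is lost and the ring aromatises.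
- The diketone comes from a β-hydroxy ketone by oxidation, and that from the aldol of the α'-enolate of benzylated 4-methoxypent-3-en-2-one with 2-(benzyloxy)cinnamaldehyde; the benzylated enone comes from 4-methoxypent-3-en-2-one and 4-(benzyloxy)benzyl bromide.

Key step: step 5

Remark on the chemistry: the target has no stereocentre. Diketone 7 is racemic at its central carbon and in equilibrium with its enols; this is of no consequence because that carbon becomes C2 of ring A.

**Route**

Step 1
Reactants: 1 (E)-4-methoxypent-3-en-2-one; 2 4-(benzyloxy)benzyl bromide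
Product: 3 (E)-1-[4-(benzyloxy)phenyl]-5-methoxyhex-4-en-3-one
Conditions: LDA (1.1 equiv), THF, −78 °C; then 2 (0.9 equiv), −78 → 0 °C
Reagents that add atoms: none
Why: LDA removes the kinetically accessible α'-proton (acetyl methyl) of the vinylogous ester rather than a γ-proton, and the lithium enolate is alkylated by the reactive benzylic bromide (SN2 enolate alkylation with Stork–Danheiser-type regiochemistry); no stereocentre is formed.

Step 2
Reactants: 4 2-(benzyloxy)benzaldehyde
Product: 5 (E)-3-[2-(benzyloxy)phenyl]prop-2-enal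
Conditions: Ph3P=CHCHO (1.1 equiv), toluene, 80 °C
Reagents that add atoms: (triphenylphosphoranylidene)acetaldehyde, O=CC=P(c1ccccc1)(c1ccccc1)c1ccccc1
Why: Wittig olefination with the stabilised formylmethylene ylide should give the E-enal, and the product enal is less electrophilic than the aryl aldehyde, so a second homologation is slow.

Step 3
Reactants: 3 (E)-1-[4-(benzyloxy)phenyl]-5-methoxyhex-4-en-3-one; 5 (E)-3-[2-(benzyloxy)phenyl]prop-2-enal
Product: 6 (1E,6E)-4-[4-(benzyloxy)benzyl]-1-[2-(benzyloxy)phenyl]-3-hydroxy-7-methoxyocta-1,6-dien-5-one (racemic mixture of diastereomers)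
Conditions: LDA (1.05 equiv), THF, −78 °C; then 5, −78 °C; AcOH quench at −78 °C
Reagents that add atoms: none
Why: Kinetic deprotonation again takes place at the α'-methylene and the lithium enolate adds 1,2 to the enal at low temperature (aldol addition); the two new stereocentres (C3, C4) form without control, which is acceptable because C3 becomes a carbonyl in step 4 and C4 an arene carbon in step 5.

Step 4
Reactants: 6 (1E,6E)-4-[4-(benzyloxy)benzyl]-1-[2-(benzyloxy)phenyl]-3-hydroxy-7-methoxyocta-1,6-dien-5-one
Product: 7 (1E,6E)-4-[4-(benzyloxy)benzyl]-1-[2-(benzyloxy)phenyl]-7-methoxyocta-1,6-diene-3,5-dione (racemic)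
Conditions: Dess–Martin periodinane (1.3 equiv), NaHCO3, CH2Cl2, 0 °C → rt
Reagents that add atoms: none
Why: Dess–Martin oxidation converts β-hydroxy ketones into 1,3-diketones under buffered, non-acidic conditions that should leave the methyl enol ether, the E-alkene and the benzyl ethers untouched; the C3 stereocentre is removed.

Step 5
Reactants: 7 (1E,6E)-4-[4-(benzyloxy)benzyl]-1-[2-(benzyloxy)phenyl]-7-methoxyocta-1,6-diene-3,5-dione
Product: 10 2-[4-(benzyloxy)benzyl]-3-[(E)-2-(2-benzyloxyphenyl)ethenyl]-5-methoxyphenol, via aldol adduct 8 (not isolated), via cyclohexadienone 9 (not isolated)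
Conditions: KOtBu (3 equiv), THF–tBuOH (4:1), 0 → 60 °C; then 1 M HCl to pH 5, 0 °C
Reagents that add atoms: none
Why: tert-Butoxide first forms the diketonate of 7; reversible proton transfer through tert-butanol then gives, in small concentration, the dienolate made by deprotonation of the enol-ether methyl (γ to the vinylogous ester), whose terminal carbon (future C6) adds to the cinnamoyl carbonyl carbon (future C1) to give aldolate 8, and E1cB loss of hydroxide to dienone 9 followed by enolisation delivers the phenoxide of 10. The closest known reaction type is the base-mediated aldol condensation and aromatisation of 1,3,5-tricarbonyl chains to resorcinols, run here in its vinylogous form with a β-methoxy enone methyl as the donor, as in the conversion of 2-methylpyrylium pseudo-bases into phenols. Ring A closes by a 6-(enolendo)-exo-trig attack on the ketone. The two stereocentres of 8 form without control and vanish on dehydration, so 10 has none and the E-alkene is not touched. The step needs carbon attack by the methyl terminus on the ketone in preference to oxygen closure onto the styryl β-carbon or the enol-ether carbon and to Michael addition through the dienolate α-carbon: the styryl ketone has no enolisable carbon, the methyl-to-carbonyl closure is the only one that gives a six-membered carbocycle able to aromatise, and the alkoxide medium keeps the oxa-Michael closure reversible while phenoxide formation is not. tert-Butoxide is chosen over methoxide or hydroxide to suppress retro-Claisen cleavage and exchange at the enol ether.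

Step 6
Reactants: 10 2-[4-(benzyloxy)benzyl]-3-[(E)-2-(2-benzyloxyphenyl)ethenyl]-5-methoxyphenol
Product: 11 2-(4-hydroxybenzyl)-3-[2-(2-hydroxyphenyl)ethyl]-5-methoxyphenol
Conditions: H2 (1 atm), 10% Pd/C, EtOAc–MeOH, rt
Reagents that add atoms: none
Why: Heterogeneous hydrogenation over palladium on carbon saturates the stilbene double bond and hydrogenolyses both benzyl aryl ethers in one operation, while the diarylmethane C–C bond, the aryl methyl ether and the arenes are inert.

**Compound list**

1 | (E)-4-methoxypent-3-en-2-one | CO/C(C)=C/C(C)=O | starting material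
2 | 4-(benzyloxy)benzyl bromide | BrCc1ccc(OCc2ccccc2)cc1 | starting material
3 | (E)-1-[4-(benzyloxy)phenyl]-5-methoxyhex-4-en-3-one | CO/C(C)=C/C(=O)CCc1ccc(OCc2ccccc2)cc1 | intermediate
4 | 2-(benzyloxy)benzaldehyde | O=Cc1ccccc1OCc1ccccc1 | starting material
5 | (E)-3-[2-(benzyloxy)phenyl]prop-2-enal | O=C/C=C/c1ccccc1OCc1ccccc1 | intermediate
6 | (1E,6E)-4-[4-(benzyloxy)benzyl]-1-[2-(benzyloxy)phenyl]-3-hydroxy-7-methoxyocta-1,6-dien-5-one (racemic diastereomer mixture) | CO/C(C)=C/C(=O)C(Cc1ccc(OCc2ccccc2)cc1)C(O)/C=C/c1ccccc1OCc1ccccc1 | intermediate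
7 | (1E,6E)-4-[4-(benzyloxy)benzyl]-1-[2-(benzyloxy)phenyl]-7-methoxyocta-1,6-diene-3,5-dione (racemic) | CO/C(C)=C/C(=O)C(Cc1ccc(OCc2ccccc2)cc1)C(=O)/C=C/c1ccccc1OCc1ccccc1 | intermediate
8 | 6-[4-(benzyloxy)benzyl]-5-[(E)-2-(2-benzyloxyphenyl)ethenyl]-5-hydroxy-3-methoxycyclohex-2-en-1-one (diastereomer mixture, not isolated) | COC1=CC(=O)C(Cc2ccc(OCc3ccccc3)cc2)C(O)(/C=C/c2ccccc2OCc2ccccc2)C1 | intermediate
9 | 2-[4-(benzyloxy)benzyl]-3-[(E)-2-(2-benzyloxyphenyl)ethenyl]-5-methoxycyclohexa-2,5-dien-1-one (not isolated) | COC1=CC(=O)C(Cc2ccc(OCc3ccccc3)cc2)=C(/C=C/c2ccccc2OCc2ccccc2)C1 | intermediate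
10 | 2-[4-(benzyloxy)benzyl]-3-[(E)-2-(2-benzyloxyphenyl)ethenyl]-5-methoxyphenol | COc1cc(O)c(Cc2ccc(OCc3ccccc3)cc2)c(/C=C/c2ccccc2OCc2ccccc2)c1 | intermediate
11 | 2-(4-hydroxybenzyl)-3-[2-(2-hydroxyphenyl)ethyl]-5-methoxyphenol | COc1cc(O)c(Cc2ccc(O)cc2)c(CCc2ccccc2O)c1 | target

**Step count**

Total steps: 6. Longest linear sequence: 5 (steps 1, 3, 4, 5, 6); step 2 is a one-step branch.

**Steps most likely to fail**

1. Step 5 (key cyclisation). Several processes can divert it:
   - the diketonate may act as a sink for base so that the enol-ether methyl is not deprotonated at a useful rate;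
   - the enol oxygen may close onto the enol-ether carbon with loss of methanol (4-pyranone formation);
   - the dienolate α-carbon may add to the styryl group in a 6-endo Michael closure;
   - retro-Claisen cleavage may occur, or the hydroxide set free on dehydration may exchange the enol-ether methoxy group.

   Fallback, setting out from 5 and 2 and rejoining at 10: ring A is built as a cyclohexane-1,3-dione and aromatised last. Aldehyde 5 is condensed with acetone (aq. NaOH) to (3E,5E)-6-[2-(benzyloxy)phenyl]hexa-3,5-dien-2-one F1. Dimethyl malonate (NaOMe, MeOH, reflux) adds 1,4 to give dimethyl 2-{(1E)-1-[2-(benzyloxy)phenyl]-5-oxohex-1-en-3-yl}propanedioate F2, which closes by Claisen condensation to methyl 2,4-dioxo-6-[(E)-2-(2-benzyloxyphenyl)ethenyl]cyclohexane-1-carboxylate F3. Saponification and decarboxylation (aq. NaOH, then HCl, heat) give 5-[(E)-2-(2-benzyloxyphenyl)ethenyl]cyclohexane-1,3-dione F4. Because F4 has a mirror plane through C2 and C5, enol etherification (MeOH, HC(OMe)3, cat. TsOH) gives a single constitutional isomer, racemic 3-methoxy-5-[(E)-2-(2-benzyloxyphenyl)ethenyl]cyclohex-2-en-1-one F5. Stork–Danheiser alkylation (LDA, THF, −78 °C; then 2) places the benzyl group on C6, next to the styryl-bearing carbon, to give 6-[4-(benzyloxy)benzyl]-3-methoxy-5-[(E)-2-(2-benzyloxyphenyl)ethenyl]cyclohex-2-en-1-one F6 (trans expected, racemic; both centres are lost later). A second α'-deprotonation (LDA) and PhSeBr give 6-[4-(benzyloxy)benzyl]-3-methoxy-6-(phenylselanyl)-5-[(E)-2-(2-benzyloxyphenyl)ethenyl]cyclohex-2-en-1-one F7. Oxidation (H2O2, pyridine, CH2Cl2, 0 °C) and syn-elimination of the selenoxide give dienone 9, which tautomerises to 10; step 6 then follows unchanged.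

2. Step 1 (alkylation of the kinetic enolate of 1). Proton exchange between product and enolate may lead to double alkylation, or equilibration may bring in the γ-enolate.

   Fallback, setting out from 1 and 5 and rejoining at 7: the two C–C bonds at the central carbon are made in the opposite order, so that the benzyl group is introduced on a stabilised diketonate. Aldehyde 5 is oxidised (NaClO2, NaH2PO4, 2-methylbut-2-ene, tBuOH–H2O; Pinnick oxidation) to (E)-3-[2-(benzyloxy)phenyl]prop-2-enoic acid F8. This is converted ((COCl)2, cat. DMF, CH2Cl2) into (E)-3-[2-(benzyloxy)phenyl]prop-2-enoyl chloride F9. The kinetic lithium enolate of 1 (2 equiv, LiHMDS, THF, −78 °C) is C-acylated with F9 to (1E,6E)-1-[2-(benzyloxy)phenyl]-7-methoxyocta-1,6-diene-3,5-dione F10. C-Benzylation of F10 with 2 (K2CO3, acetone, rt) gives 7, so steps 3 and 4 are bypassed as well.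

3. Step 3 (aldol addition). The adduct may revert by retro-aldol on warming, the new hydroxyl may close onto the enol-ether carbon with loss of methanol during work-up or chromatography, or 3 may be enolised in part at the γ-methyl.

   Fallback, setting out from 3 and 4 and rejoining at 7: the diketone is made at the carboxylic oxidation level without a free hydroxyl. Aldehyde 4 is olefinated with diethyl {2-[methoxy(methyl)amino]-2-oxoethyl}phosphonate (NaH, THF; Horner–Wadsworth–Emmons) to (E)-3-[2-(benzyloxy)phenyl]-N-methoxy-N-methylprop-2-enamide F11. The lithium enolate of 3 (LDA, THF, −78 → 0 °C) is acylated with F11; the chelated tetrahedral adduct collapses on mild aqueous work-up to 7, so steps 2 to 4 are replaced.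

**Further compounds**

F1 | step 5 | (3E,5E)-6-[2-(benzyloxy)phenyl]hexa-3,5-dien-2-one | CC(=O)/C=C/C=C/c1ccccc1OCc1ccccc1
F2 | step 5 | dimethyl 2-{(1E)-1-[2-(benzyloxy)phenyl]-5-oxohex-1-en-3-yl}propanedioate (racemic) | COC(=O)C(C(=O)OC)C(CC(C)=O)/C=C/c1ccccc1OCc1ccccc1
F3 | step 5 | methyl 2,4-dioxo-6-[(E)-2-(2-benzyloxyphenyl)ethenyl]cyclohexane-1-carboxylate | COC(=O)C1C(=O)CC(=O)CC1/C=C/c1ccccc1OCc1ccccc1
F4 | step 5 | 5-[(E)-2-(2-benzyloxyphenyl)ethenyl]cyclohexane-1,3-dione | O=C1CC(=O)CC(/C=C/c2ccccc2OCc2ccccc2)C1
F5 | step 5 | 3-methoxy-5-[(E)-2-(2-benzyloxyphenyl)ethenyl]cyclohex-2-en-1-one (racemic) | COC1=CC(=O)CC(/C=C/c2ccccc2OCc2ccccc2)C1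
F6 | step 5 | 6-[4-(benzyloxy)benzyl]-3-methoxy-5-[(E)-2-(2-benzyloxyphenyl)ethenyl]cyclohex-2-en-1-one (racemic, trans expected) | COC1=CC(=O)C(Cc2ccc(OCc3ccccc3)cc2)C(/C=C/c2ccccc2OCc2ccccc2)C1
F7 | step 5 | 6-[4-(benzyloxy)benzyl]-3-methoxy-6-(phenylselanyl)-5-[(E)-2-(2-benzyloxyphenyl)ethenyl]cyclohex-2-en-1-one (racemic) | COC1=CC(=O)C(Cc2ccc(OCc3ccccc3)cc2)([Se]c2ccccc2)C(/C=C/c2ccccc2OCc2ccccc2)C1
F8 | step 1 | (E)-3-[2-(benzyloxy)phenyl]prop-2-enoic acid | OC(=O)/C=C/c1ccccc1OCc1ccccc1
F9 | step 1 | (E)-3-[2-(benzyloxy)phenyl]prop-2-enoyl chloride | ClC(=O)/C=C/c1ccccc1OCc1ccccc1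
F10 | step 1 | (1E,6E)-1-[2-(benzyloxy)phenyl]-7-methoxyocta-1,6-diene-3,5-dione | CO/C(C)=C/C(=O)CC(=O)/C=C/c1ccccc1OCc1ccccc1
F11 | step 3 | (E)-3-[2-(benzyloxy)phenyl]-N-methoxy-N-methylprop-2-enamide | CON(C)C(=O)/C=C/c1ccccc1OCc1ccccc1
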